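The route removes O1 and C2 of the oxolane as formaldehyde by cutting C2–C3 and O1–C5. What remains, C3–C4–C5, is a 1,3-dipole. The key step exploits the free para-hydroxyl of the guaiacyl ring on C5 (donor) and the syringoyl ketone next to C3 (acceptor). The precursor is an enantioenriched donor–acceptor cyclopropane with that phenol silylated and a removable benzyl ester on the acceptor carbon. Fluoride frees the phenolate and the ring opens to a p-quinone methide enolate. Aldol addition to formaldehyde, then oxa-1,6-addition, builds the oxolane in one operation, echoing the quinone methide trapping of lignan biosynthesis. The planar methide lets C4 alone dictate C5.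

Key step: step 8

Remark: the carbon bearing both the aroyl group and the benzyl ester (C1 in 7–9 and 11, C3 in 14 and 15, and in 13) is expected as an epimer mixture and is written without descriptor, because steps 8 and 9 erase it; oxolane numbering is O1, C2 (CH2), C3 (aroyl), C4 (CH2OH), C5 (aryl).

Step 1
Reactants: 1 (E)-coniferaldehyde [(E)-3-(4-hydroxy-3-methoxyphenyl)prop-2-enal]
Product: 2 (E)-3-[4-(tert-butyldimethylsilyloxy)-3-methoxyphenyl]prop-2-enal
Conditions: TBSCl, imidazole, CH2Cl2, rt
Reagents that add atoms: tert-butyldimethylsilyl chloride, CC(C)(C)[Si](C)(C)Cl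
Why: Imidazole-promoted O-silylation of the phenol; the aryl silyl ether should survive steps 5–7 and is the fluoride-labile trigger of step 8.

Step 2
Reactants: 3 acetosyringone [1-(4-hydroxy-3,5-dimethoxyphenyl)ethanone]
Product: 4 1-[4-(benzyloxy)-3,5-dimethoxyphenyl]ethanone
Conditions: BnBr, K2CO3, DMF, 60 °C
Reagents that add atoms: benzyl bromide, BrCc1ccccc1
Why: Williamson ether synthesis on the acidic syringyl phenol; the benzyl ether keeps the future ketone a strong acceptor (no second phenolate in step 8) and falls in step 9.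

Step 3
Reactants: 4 1-[4-(benzyloxy)-3,5-dimethoxyphenyl]ethanone
Product: 5 benzyl 3-[4-(benzyloxy)-3,5-dimethoxyphenyl]-3-oxopropanoate
Conditions: NaH, (BnO)2CO, THF, reflux; then aq. HCl
Reagents that add atoms: dibenzyl carbonate, O=C(OCc1ccccc1)OCc1ccccc1
Why: Crossed Claisen condensation of the methyl ketone enolate with a non-enolisable carbonate, pulled to completion by deprotonation of the β-keto ester formed.

Step 4
Reactants: 5 benzyl 3-[4-(benzyloxy)-3,5-dimethoxyphenyl]-3-oxopropanoate
Product: 6 benzyl 2-bromo-3-[4-(benzyloxy)-3,5-dimethoxyphenyl]-3-oxopropanoate (racemic, configurationally labile)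
Conditions: NBS (1.0 equiv), NH4OAc (10 mol%), Et2O, rt
Reagents that add atoms: N-bromosuccinimide, O=C1CCC(=O)N1Br
Why: Electrophilic α-bromination of the enolised 1,3-dicarbonyl compound, which should be much faster than substitution on the acyl-deactivated arene when one equivalent of NBS is used without radical initiation.

Step 5
Reactants: 2 (E)-3-[4-(tert-butyldimethylsilyloxy)-3-methoxyphenyl]prop-2-enal; 6 benzyl 2-bromo-3-[4-(benzyloxy)-3,5-dimethoxyphenyl]-3-oxopropanoate
Product: 7 benzyl (2R,3S)-1-[4-(benzyloxy)-3,5-dimethoxybenzoyl]-2-formyl-3-[4-(tert-butyldimethylsilyloxy)-3-methoxyphenyl]cyclopropane-1-carboxylate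
Conditions: (S)-2-[diphenyl(trimethylsilyloxy)methyl]pyrrolidine (20 mol%), 2,6-lutidine, CH2Cl2, 0 °C
Reagents that add atoms: none
Why: Michael-initiated ring closure under iminium–enamine catalysis: the CPh2(OSiMe3) group of the S catalyst shields one face of the E-iminium ion, so the bromo keto ester carbon adds to the β-carbon from the open face (3S), and the enamine carbon then displaces bromide 3-exo-tet anti to the aryl group (2R, formyl trans to aryl), the C1 epimer composition being without consequence.

Step 6
Reactants: 7 benzyl (2R,3S)-1-[4-(benzyloxy)-3,5-dimethoxybenzoyl]-2-formyl-3-[4-(tert-butyldimethylsilyloxy)-3-methoxyphenyl]cyclopropane-1-carboxylate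
Product: 8 benzyl (2R,3S)-1-[4-(benzyloxy)-3,5-dimethoxybenzoyl]-2-(hydroxymethyl)-3-[4-(tert-butyldimethylsilyloxy)-3-methoxyphenyl]cyclopropane-1-carboxylate
Conditions: NaBH4, MeOH–THF, −40 °C
Reagents that add atoms: none
Why: Chemoselective hydride reduction, because the aldehyde reacts far faster than the hindered, electron-rich aryl ketone next to a quaternary carbon, while the low temperature should suppress lactonisation and enolisation so that C2 is retained.

Step 7
Reactants: 8 benzyl (2R,3S)-1-[4-(benzyloxy)-3,5-dimethoxybenzoyl]-2-(hydroxymethyl)-3-[4-(tert-butyldimethylsilyloxy)-3-methoxyphenyl]cyclopropane-1-carboxylate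
Product: 9 benzyl (2R,3S)-1-[4-(benzyloxy)-3,5-dimethoxybenzoyl]-2-({[(benzyloxy)carbonyl]oxy}methyl)-3-[4-(tert-butyldimethylsilyloxy)-3-methoxyphenyl]cyclopropane-1-carboxylate
Conditions: CbzCl, pyridine, CH2Cl2, 0 °C
Reagents that add atoms: benzyl chloroformate, O=C(Cl)OCc1ccccc1
Why: O-acylation of the primary alcohol with a chloroformate gives a benzyl carbonate that blocks lactonisation and formal formation in step 8 and is as easily hydrogenolysed as the benzyl ester.

Step 8
Reactants: 9 benzyl (2R,3S)-1-[4-(benzyloxy)-3,5-dimethoxybenzoyl]-2-({[(benzyloxy)carbonyl]oxy}methyl)-3-[4-(tert-butyldimethylsilyloxy)-3-methoxyphenyl]cyclopropane-1-carboxylate; 10 formaldehyde (charged as paraformaldehyde)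
Product: 14 benzyl (4R,5S)-3-[4-(benzyloxy)-3,5-dimethoxybenzoyl]-4-({[(benzyloxy)carbonyl]oxy}methyl)-5-(4-hydroxy-3-methoxyphenyl)oxolane-3-carboxylate, via cyclopropane phenolate 11 (not isolated), via quinone methide enolate 12 (not isolated), via quinone methide alkoxide 13 (not isolated)
Conditions: (CH2O)n (excess), Bu4NF (1.1 equiv), THF, 0 °C to rt; then AcOH
Reagents that add atoms: none
Why: Proposed new method: fluoride removes the silyl group, phenolate 11 pushes through the guaiacyl ring into the strained C1–C3 bond of the cyclopropane and releases the p-quinone methide enolate 12, whose carbon adds to formaldehyde (aldol, new C–C bond) to give alkoxide 13, which adds to the methide carbon (oxa-1,6-addition, new C–O bond) with rearomatisation. The closest known reaction types are the Lewis-acid-catalysed (3+2) annulation of donor–acceptor cyclopropanes with aldehydes and the fluoride-triggered opening of 2-(4-silyloxyaryl)cyclopropane-1,1-dicarboxylates to p-quinone methides that are trapped by external nucleophiles; relaying the enolate through an aldehyde back onto the methide is the new element. The oxolane closes 5-exo-trig, the alkoxide attacking the exocyclic methide C=C. C5 is controlled by the untouched neighbour C4: in the conformer free of allylic 1,3-strain (C4–H eclipsing the methide C=C) the tethered alkoxide reaches only the face that places aryl trans to CH2OCbz, and because the phenolate can reopen the ring the trans isomer is also the product of equilibration, so the benzylic configuration of 9 does not matter, whereas the stereospecific Lewis-acid variant would invert it and give the cis isomer. The quaternary C3 forms as an epimer mixture that step 9 erases. The step needs C-hydroxymethylation to win over reclosure of 12 (3-exo C-attack back to 11 or 5-exo O-attack to a dihydrofuran) and over arene hydroxymethylation: both reclosures are reversible because a stabilised enolate leaves readily from a 4-oxidobenzyl position while the alkoxide adduct is the sink, excess formaldehyde speeds the aldol step, the carbonate keeps the CH2OH group out of play, and the absence of acid spares the electron-rich rings.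

Step 9
Reactants: 14 benzyl (4R,5S)-3-[4-(benzyloxy)-3,5-dimethoxybenzoyl]-4-({[(benzyloxy)carbonyl]oxy}methyl)-5-(4-hydroxy-3-methoxyphenyl)oxolane-3-carboxylate
Product: 16 [(3S,4R,5S)-5-(4-hydroxy-3-methoxyphenyl)-4-(hydroxymethyl)oxolan-3-yl](4-hydroxy-3,5-dimethoxyphenyl)methanone, via debenzylated keto acid 15 (not isolated)
Conditions: H2 (1 atm), 10% Pd/C, EtOAc–EtOH, rt; filter; then AcOH (cat.), 50 °C
Reagents that add atoms: none
Why: Catalytic hydrogenolysis cleaves the benzyl ester, the aryl benzyl ether and the benzyl carbonate (which loses CO2), all faster than the cyclic benzylic ether, and the β-keto acid 15 decarboxylates through its six-membered transition state to an enol whose ketonisation, reversible under the mildly acidic conditions, should leave the epimerisable C3 trans to the C4 hydroxymethyl group (3S), with C4 and C5 untouched.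

Compound list
1 | (E)-coniferaldehyde | COc1cc(/C=C/C=O)ccc1O | starting material
2 | (E)-3-[4-(tert-butyldimethylsilyloxy)-3-methoxyphenyl]prop-2-enal | COc1cc(/C=C/C=O)ccc1O[Si](C)(C)C(C)(C)C | intermediate
3 | acetosyringone | CC(=O)c1cc(OC)c(O)c(OC)c1 | starting material
4 | 1-[4-(benzyloxy)-3,5-dimethoxyphenyl]ethanone | CC(=O)c1cc(OC)c(OCc2ccccc2)c(OC)c1 | intermediate
5 | benzyl 3-[4-(benzyloxy)-3,5-dimethoxyphenyl]-3-oxopropanoate | O=C(CC(=O)c1cc(OC)c(OCc2ccccc2)c(OC)c1)OCc3ccccc3 | intermediate
6 | benzyl 2-bromo-3-[4-(benzyloxy)-3,5-dimethoxyphenyl]-3-oxopropanoate (racemic) | O=C(C(Br)C(=O)c1cc(OC)c(OCc2ccccc2)c(OC)c1)OCc3ccccc3 | intermediate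
7 | benzyl (2R,3S)-1-aroyl-2-formyl-3-(4-silyloxy-3-methoxyphenyl)cyclopropane-1-carboxylate, formyl trans to aryl, C1 epimers | O=C[C@@H]1[C@@H](c2ccc(O[Si](C)(C)C(C)(C)C)c(OC)c2)C1(C(=O)OCc3ccccc3)C(=O)c4cc(OC)c(OCc5ccccc5)c(OC)c4 | intermediate
8 | (2R,3S)-2-hydroxymethyl analogue of 7 | OC[C@@H]1[C@@H](c2ccc(O[Si](C)(C)C(C)(C)C)c(OC)c2)C1(C(=O)OCc3ccccc3)C(=O)c4cc(OC)c(OCc5ccccc5)c(OC)c4 | intermediate
9 | (2R,3S) benzyl carbonate of 8 | O=C(OCc1ccccc1)OC[C@@H]2[C@@H](c3ccc(O[Si](C)(C)C(C)(C)C)c(OC)c3)C2(C(=O)OCc4ccccc4)C(=O)c5cc(OC)c(OCc6ccccc6)c(OC)c5 | intermediate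
10 | formaldehyde (as paraformaldehyde) | C=O | starting material
11 | tetrabutylammonium phenolate of desilylated 9 | O=C(OCc1ccccc1)OC[C@@H]2[C@@H](c3ccc([O-])c(OC)c3)C2(C(=O)OCc4ccccc4)C(=O)c5cc(OC)c(OCc6ccccc6)c(OC)c5.CCCC[N+](CCCC)(CCCC)CCCC | intermediate
12 | ring-opened p-quinone methide β-keto ester enolate (Bu4N salt), R at CH(CH2OCbz) | COC1=CC(=C[C@@H](COC(=O)OCc2ccccc2)C(C(=O)OCc3ccccc3)=C([O-])c4cc(OC)c(OCc5ccccc5)c(OC)c4)C=CC1=O.CCCC[N+](CCCC)(CCCC)CCCC | intermediate
13 | hydroxymethylated p-quinone methide alkoxide (Bu4N salt), R at CH(CH2OCbz) | COC1=CC(=C[C@@H](COC(=O)OCc2ccccc2)C(C[O-])(C(=O)OCc3ccccc3)C(=O)c4cc(OC)c(OCc5ccccc5)c(OC)c4)C=CC1=O.CCCC[N+](CCCC)(CCCC)CCCC | intermediate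
14 | benzyl (4R,5S)-3-aroyl-4-(CbzOCH2)-5-(4-hydroxy-3-methoxyphenyl)oxolane-3-carboxylate, 4,5-trans, C3 epimers | COc1cc([C@H]2OCC(C(=O)OCc3ccccc3)(C(=O)c4cc(OC)c(OCc5ccccc5)c(OC)c4)[C@@H]2COC(=O)OCc6ccccc6)ccc1O | intermediate
15 | (4R,5S)-3-(4-hydroxy-3,5-dimethoxybenzoyl)-5-(4-hydroxy-3-methoxyphenyl)-4-(hydroxymethyl)oxolane-3-carboxylic acid | COc1cc([C@H]2OCC(C(=O)O)(C(=O)c3cc(OC)c(O)c(OC)c3)[C@@H]2CO)ccc1O | intermediate
16 | [(3S,4R,5S)-5-(4-hydroxy-3-methoxyphenyl)-4-(hydroxymethyl)oxolan-3-yl](4-hydroxy-3,5-dimethoxyphenyl)methanone, all-trans | COc1cc([C@H]2OC[C@@H](C(=O)c3cc(OC)c(O)c(OC)c3)[C@@H]2CO)ccc1O | target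

Total step count: 9. Longest linear sequence: 8 (steps 2–9 from acetosyringone).

Steps most likely to fail

1. Step 8 (bears the label).
- What may go wrong: reclosure of the opened ring may outrun the aldol step. The quinone methide may tautomerise to a styrene with loss of the C4 stereocentre. Adventitious hydroxide may cleave the non-enolisable keto ester by a retro-Claisen reaction.
- Fallback: it uses known chemistry and makes the two bonds one after the other. It sets out from 9 and returns at 14. Sc(OTf)3-catalysed opening of the donor–acceptor cyclopropane by acetic acid as O-nucleophile should give the ring-opened benzylic acetate F1. Base-catalysed hydroxymethylation of its keto ester (aq. CH2O, KHCO3, THF) should give the hydroxymethylated benzylic acetate F2. Bu4NF then removes the silyl group, acetate leaves by 1,6-elimination, and the primary alcohol already in place adds to the quinone methide to give 14.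

2. Step 5.
- What may go wrong: addition to the electron-rich iminium ion may be slow. Halogen may transfer from the bromo keto ester to the enamine. Base may open the formyl cyclopropane by expulsion of the stabilised keto ester anion, which would erase the C2 centre.
- Fallback: the aroyl group is brought in after the cyclopropane. It sets out from 2 and returns at 8. The same aminocatalyst is used with the malonate partner dibenzyl 2-bromomalonate F3 (from dibenzyl malonate and NBS) to give the formyl cyclopropane diester F4. NaBH4 reduction is now allowed to lactonise onto the cis ester, giving the bicyclic lactone ester F5. Separately, 4-bromo-2,6-dimethoxyphenol is benzylated to the aryl bromide F6, which n-BuLi converts into the aryllithium F7. Adding this at −78 °C to the strained lactone carbonyl, more reactive than the benzyl ester, and collapsing the hemiketal on work-up should give 8 as a single C1 epimer.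

3. Step 9.
- What may go wrong: the cyclic benzylic C5–O1 bond, activated by the free para-hydroxyl, may be hydrogenolysed. The aryl ketone may be reduced. Equilibration at C3 may stay incomplete.
- Fallback: the sensitive benzylic ether is temporarily deactivated. It sets out from 14 and returns at 16. Acetylation of the guaiacyl phenol (Ac2O, pyridine) gives the aryl acetate F8, whose electron-poorer ring should resist benzylic C–O cleavage. Hydrogenolysis and decarboxylation as in step 9 give the monoacetate of the target F9. Neutral deacetylation of the aryl acetate (NH4OAc, aq. MeOH) gives 16.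

Further compounds
F1 | step 8 | benzyl (3R)-4-acetoxy-2-[4-(benzyloxy)-3,5-dimethoxybenzoyl]-3-({[(benzyloxy)carbonyl]oxy}methyl)-4-[4-(tert-butyldimethylsilyloxy)-3-methoxyphenyl]butanoate (C2 and C4 epimers) | CC(=O)OC(c1ccc(O[Si](C)(C)C(C)(C)C)c(OC)c1)[C@@H](COC(=O)OCc2ccccc2)C(C(=O)OCc3ccccc3)C(=O)c4cc(OC)c(OCc5ccccc5)c(OC)c4
F2 | step 8 | 2-(hydroxymethyl) derivative of F1, (3R) | CC(=O)OC(c1ccc(O[Si](C)(C)C(C)(C)C)c(OC)c1)[C@@H](COC(=O)OCc2ccccc2)C(CO)(C(=O)OCc3ccccc3)C(=O)c4cc(OC)c(OCc5ccccc5)c(OC)c4
F3 | step 5 | dibenzyl 2-bromomalonate | O=C(OCc1ccccc1)C(Br)C(=O)OCc2ccccc2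
F4 | step 5 | dibenzyl (2R,3S)-2-formyl-3-[4-(tert-butyldimethylsilyloxy)-3-methoxyphenyl]cyclopropane-1,1-dicarboxylate | O=C[C@@H]1[C@@H](c2ccc(O[Si](C)(C)C(C)(C)C)c(OC)c2)C1(C(=O)OCc3ccccc3)C(=O)OCc4ccccc4
F5 | step 5 | benzyl (1R,5R,6S)-6-[4-(tert-butyldimethylsilyloxy)-3-methoxyphenyl]-2-oxo-3-oxabicyclo[3.1.0]hexane-1-carboxylate | O=C1OC[C@@H]2[C@@H](c3ccc(O[Si](C)(C)C(C)(C)C)c(OC)c3)[C@]12C(=O)OCc4ccccc4
F6 | step 5 | 2-(benzyloxy)-5-bromo-1,3-dimethoxybenzene | COc1cc(Br)cc(OC)c1OCc2ccccc2
F7 | step 5 | [4-(benzyloxy)-3,5-dimethoxyphenyl]lithium | [Li]c1cc(OC)c(OCc2ccccc2)c(OC)c1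
F8 | step 9 | aryl acetate of 14 | COc1cc([C@H]2OCC(C(=O)OCc3ccccc3)(C(=O)c4cc(OC)c(OCc5ccccc5)c(OC)c4)[C@@H]2COC(=O)OCc6ccccc6)ccc1OC(C)=O
F9 | step 9 | guaiacyl O-acetate of 16, (3S,4R,5S) | COc1cc([C@H]2OC[C@@H](C(=O)c3cc(OC)c(O)c(OC)c3)[C@@H]2CO)ccc1OC(C)=O
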